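**Retrosynthetic overview**

1. Numbering: decalin carbons C1–C10 as in drimanes (ring A = C1–C5 and C10, gem-dimethyl on C4; ring B = C5–C10), C11 = the ArCH2 carbon. The hydroxyquinone is unmasked last by Teuber oxidation of a resorcinol freed from its bis-MOM ether.
2. Ring A is closed last: the C4–C5 bond is formed by an iron-hydride HAT radical cyclization of a C3=C4 alkene onto the C5 ketone, which also creates the tertiary C5–OH.
3. Ring B comes from a cyclopentanone (C5, C6, C7, C8, C9) by one-carbon ring enlargement: a lithium carbenoid carbon (C10) that already carries the C1–C4 chain is inserted between C5 and the quaternary C9.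
4. The cyclopentanone comes from cyclopent-2-enone, Me2Zn and the aryl aldehyde (asymmetric conjugate addition–aldol sets C8, reductive methylation sets C9); the aldehyde comes from isovanillin.
5. Enabling feature: in ring B the ring-fusion CH (C10) lies between the oxygen-bearing C5 and the fully substituted C9. This O–C5–C10–C9(quaternary) pattern is what a 1,2-shift of the more substituted α-carbon in a β-oxido carbenoid leaves behind. Ring order: five-membered precursor, then ring B, then ring A.

Key step: step 8

Ar = 3-methoxy-2,6-bis(methoxymethoxy)phenyl.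
Remark on the chemistry: the carbinol centres of 9, 10, 19 and 20 and the alkene geometry of 11 (drawn E) are left uncontrolled, because each is erased in the next event.

**Route**

Step 1
Reactants: 1 isovanillin (3-hydroxy-4-methoxybenzaldehyde)
Product: 3 4-methoxybenzene-1,3-diol, via 3-hydroxy-4-methoxyphenyl formate 2 (not isolated)
Conditions: mCPBA, CH2Cl2, 0 °C to rt; then K2CO3 (cat.), MeOH, rt
Reagents that add atoms: 3-chloroperoxybenzoic acid (mCPBA), OOC(=O)c1cccc(Cl)c1
Why: Baeyer–Villiger oxidation of an electron-rich benzaldehyde (aryl migration, Dakin-type) followed by methanolysis of the aryl formate should give the resorcinol.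

Step 2
Reactants: 3 4-methoxybenzene-1,3-diol
Product: 4 1-methoxy-2,4-bis(methoxymethoxy)benzene
Conditions: MOMCl, i-Pr2NEt, CH2Cl2, 0 °C to rt
Reagents that add atoms: chloromethyl methyl ether (MOMCl), COCCl
Why: Double O-alkylation of the phenols (Williamson-type) installs base-stable MOM groups that also direct the metalation of step 3.

Step 3
Reactants: 4 1-methoxy-2,4-bis(methoxymethoxy)benzene
Product: 6 3-methoxy-2,6-bis(methoxymethoxy)benzaldehyde, via [3-methoxy-2,6-bis(methoxymethoxy)phenyl]lithium 5 (not isolated)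
Conditions: n-BuLi, THF, 0 °C; DMF, 0 °C to rt; H2O
Reagents that add atoms: N,N-dimethylformamide (DMF), CN(C)C=O
Why: Directed ortho-metalation should take place at the carbon flanked by both OMOM groups, and the aryllithium is formylated by DMF.

Step 4
Reactants: 7 cyclopent-2-en-1-one; 6 3-methoxy-2,6-bis(methoxymethoxy)benzaldehyde
Product: 9 (2S,3S)-2-[hydroxy(Ar)methyl]-3-methylcyclopentan-1-one as both carbinol epimers, via methylzinc (S)-3-methylcyclopent-1-en-1-olate 8 (not isolated)
Conditions: Me2Zn, Cu(OTf)2 (2 mol %), binaphthol-derived bis(1-phenylethyl)amine phosphoramidite (4 mol %, the antipode that gives 3S), toluene, −30 °C, 6 present; then H2O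
Reagents that add atoms: dimethylzinc, C[Zn]C
Why: Copper-catalysed asymmetric conjugate addition sets C8, and the zinc enolate, formed only toward C9, is captured by aldehyde 6 in a tandem aldol addition trans to the new methyl group.

Step 5
Reactants: 9 (2S,3S)-2-[hydroxy(Ar)methyl]-3-methylcyclopentan-1-one
Product: 11 (3S,E)-2-(Ar-methylidene)-3-methylcyclopentan-1-one, via keto methanesulfonate 10 (not isolated)
Conditions: MsCl, Et3N, CH2Cl2, 0 °C to rt
Reagents that add atoms: none
Why: Mesylation and E1cB elimination across the acidic C9–H should give the conjugated exocyclic enone, which erases the carbinol mixture.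

Step 6
Reactants: 11 (3S,E)-2-(Ar-methylidene)-3-methylcyclopentan-1-one
Product: 13 (2S,3S)-2-(ArCH2)-2,3-dimethylcyclopentan-1-one, via lithium (S)-2-(ArCH2)-3-methylcyclopent-1-en-1-olate 12 (not isolated)
Conditions: LiBH(s-Bu)3, THF, −78 °C; then MeI, −78 to 0 °C
Reagents that add atoms: iodomethane, CI
Why: Conjugate hydride addition (reductive alkylation of an enone) generates the C5–C9 enolate regiospecifically, and MeI should attack anti to the C8 methyl group, so the quaternary centre C9 is formed with CH2Ar cis to that methyl group.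

Step 7
Reactants: 14 dibromomethane; 15 5-bromo-2-methylpent-2-ene
Product: 17 6,6-dibromo-2-methylhex-2-ene, via dibromomethyllithium 16 (not isolated)
Conditions: LiN(i-Pr)2, THF, −95 °C; then 15, HMPA, −95 to −60 °C
Reagents that add atoms: none
Why: Alkylation of a lithium carbenoid: dibromomethyllithium should displace the primary bromide (SN2, promoted by HMPA) at a temperature where it does not decompose.

Step 8
Reactants: 17 6,6-dibromo-2-methylhex-2-ene; 13 (2S,3S)-2-(ArCH2)-2,3-dimethylcyclopentan-1-one
Product: 22 (2S,3S,4S)-3-(ArCH2)-3,4-dimethyl-2-(4-methylpent-3-en-1-yl)cyclohexan-1-one, via (1,1-dibromo-5-methylhex-4-en-1-yl)lithium 18 (not isolated), via lithium β-oxido dibromide 19 (not isolated), via lithium β-oxido carbenoid 20 (not isolated), via ring-enlarged lithium enolate 21 (not isolated)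
Conditions: 17, LiN(i-Pr)2, THF/Et2O, −100 °C; then 13, −100 to −78 °C; then n-BuLi, −95 to −40 °C; then AcOH, −78 °C
Reagents that add atoms: none
Why: Lithiated dibromide 18 adds to the carbonyl of 13 to give alkoxide 19, bromine–lithium exchange gives the β-oxido carbenoid 20, and the ring bond C5–C9 then shifts to the carbenoid carbon C10 with loss of LiBr, so that ring B appears as the lithium enolate 21, which is protonated to 22. The closest known reaction type is the one-carbon ring enlargement of cyclic ketones through β-oxido carbenoids made from lithiated gem-dibromides (1,1-dibromoalkanes included), in which the more substituted α-carbon migrates. Ring B is closed not by a cyclization but by this 1,2-alkyl shift: the C9–C10 bond forms as C5–C9 breaks in a three-centre transition state, and C9 migrates with retention, so C8 and C9 are carried over unchanged. The new stereocentre C10 is set in the protonation of 21: allylic 1,2-strain with the side chain on C10 places the larger CH2Ar group of C9 pseudoaxial, the proton enters axially on the opposite face, and the side chain ends equatorial and cis to CH2Ar, which should also be the more stable epimer. The step needs carbonyl addition to win over enolization and C9 to migrate rather than C6: 13 can enolize only toward C6 and is attacked at −100 °C, where addition of lithiated gem-dibromides should outrun proton transfer, and the quaternary, more electron-rich C9 has the higher migratory aptitude. The enolate is formed only between C5 and C10, a regiochemistry that deprotonation of the ketone could not give.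

Step 9
Reactants: 22 (2S,3S,4S)-3-(ArCH2)-3,4-dimethyl-2-(4-methylpent-3-en-1-yl)cyclohexan-1-one
Product: 23 (1S,2S,4aR,8aS)-1-(ArCH2)-1,2,5,5-tetramethyloctahydronaphthalen-4a(2H)-ol
Conditions: Fe(acac)3 (0.3 equiv), PhSiH3, EtOH, 60 °C
Reagents that add atoms: none
Why: Hydrogen-atom transfer from an iron hydride to the trisubstituted alkene gives the tertiary C4 radical, which should close ring A by 6-exo attack on the C5 carbonyl from the equatorial side because the axial CH2Ar on C9 blocks the axial face, so that C5–OH ends axial, cis to CH2Ar, with a trans ring fusion, the alkoxy radical then being reduced by divalent iron and protonated (metal-hydride HAT radical cyclization of an alkene-tethered ketone).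

Step 10
Reactants: 23 (1S,2S,4aR,8aS)-1-(ArCH2)-1,2,5,5-tetramethyloctahydronaphthalen-4a(2H)-ol
Product: 24 2-{[(1S,2S,4aR,8aS)-4a-hydroxy-1,2,5,5-tetramethyldecahydronaphthalen-1-yl]methyl}-4-methoxybenzene-1,3-diol
Conditions: ZnBr2, n-PrSH, CH2Cl2, 0 °C
Reagents that add atoms: none
Why: Lewis-acid-assisted acetal exchange with the thiol (MOM cleavage) should free both phenols without protic acid, which the acid-labile tertiary C5–OH would not tolerate.

Step 11
Reactants: 24 2-{[(1S,2S,4aR,8aS)-4a-hydroxy-1,2,5,5-tetramethyldecahydronaphthalen-1-yl]methyl}-4-methoxybenzene-1,3-diol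
Product: 25 2-hydroxy-3-{[(1S,2S,4aR,8aS)-4a-hydroxy-1,2,5,5-tetramethyldecahydronaphthalen-1-yl]methyl}-5-methoxycyclohexa-2,5-diene-1,4-dione
Conditions: (KSO3)2NO (2.2 equiv), KH2PO4 buffer, acetone/H2O, rt
Reagents that add atoms: potassium nitrosodisulfonate, [K+].[K+].[O]N(S(=O)(=O)[O-])S(=O)(=O)[O-]
Why: Teuber oxidation: the phenol next to OMe should be oxidised through its phenoxyl radical at the free para carbon to the p-quinone, while the second hydroxyl stays as the 2-hydroxy group of the hydroxyquinone.

**Compound list**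

1 | isovanillin (3-hydroxy-4-methoxybenzaldehyde) | COc1ccc(C=O)cc1O | starting material
2 | 3-hydroxy-4-methoxyphenyl formate | COc1ccc(OC=O)cc1O | intermediate
3 | 4-methoxybenzene-1,3-diol | COc1ccc(O)cc1O | intermediate
4 | 1-methoxy-2,4-bis(methoxymethoxy)benzene | COCOc1ccc(OC)c(OCOC)c1 | intermediate
5 | [3-methoxy-2,6-bis(methoxymethoxy)phenyl]lithium | [Li]c1c(OCOC)ccc(OC)c1OCOC | intermediate
6 | 3-methoxy-2,6-bis(methoxymethoxy)benzaldehyde | COc1ccc(OCOC)c(C=O)c1OCOC | intermediate
7 | cyclopent-2-en-1-one | O=C1CCC=C1 | starting material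
8 | methylzinc (S)-3-methylcyclopent-1-en-1-olate | C[Zn]OC1=C[C@@H](C)CC1 | intermediate
9 | (2S,3S)-2-{hydroxy[3-methoxy-2,6-bis(methoxymethoxy)phenyl]methyl}-3-methylcyclopentan-1-one, both carbinol epimers | COc1ccc(OCOC)c(C(O)[C@@H]2[C@@H](C)CCC2=O)c1OCOC | intermediate
10 | methanesulfonate ester of the carbinol of 9 | COc1ccc(OCOC)c(C(OS(C)(=O)=O)[C@@H]2[C@@H](C)CCC2=O)c1OCOC | intermediate
11 | (3S,E)-2-{[3-methoxy-2,6-bis(methoxymethoxy)phenyl]methylidene}-3-methylcyclopentan-1-one | COc1ccc(OCOC)c(/C=C2/C(=O)CC[C@@H]2C)c1OCOC | intermediate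
12 | lithium (S)-2-{[3-methoxy-2,6-bis(methoxymethoxy)phenyl]methyl}-3-methylcyclopent-1-en-1-olate | COc1ccc(OCOC)c(CC2=C(O[Li])CC[C@@H]2C)c1OCOC | intermediate
13 | (2S,3S)-2-{[3-methoxy-2,6-bis(methoxymethoxy)phenyl]methyl}-2,3-dimethylcyclopentan-1-one | COc1ccc(OCOC)c(C[C@@]2(C)[C@@H](C)CCC2=O)c1OCOC | intermediate
14 | dibromomethane | BrCBr | starting material
15 | 5-bromo-2-methylpent-2-ene | CC(C)=CCCBr | starting material
16 | dibromomethyllithium | [Li]C(Br)Br | intermediate
17 | 6,6-dibromo-2-methylhex-2-ene | CC(C)=CCCC(Br)Br | intermediate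
18 | (1,1-dibromo-5-methylhex-4-en-1-yl)lithium | [Li]C(Br)(Br)CCC=C(C)C | intermediate
19 | lithium (2S,3S)-1-(1,1-dibromo-5-methylhex-4-en-1-yl)-2-(ArCH2)-2,3-dimethylcyclopentan-1-olate, both C1 epimers | COc1ccc(OCOC)c(C[C@@]2(C)[C@@H](C)CCC2(O[Li])C(Br)(Br)CCC=C(C)C)c1OCOC | intermediate
20 | lithium (2S,3S)-1-(1-bromo-1-lithio-5-methylhex-4-en-1-yl)-2-(ArCH2)-2,3-dimethylcyclopentan-1-olate (β-oxido carbenoid) | COc1ccc(OCOC)c(C[C@@]2(C)[C@@H](C)CCC2(O[Li])C([Li])(Br)CCC=C(C)C)c1OCOC | intermediate
21 | lithium (3S,4S)-3-(ArCH2)-3,4-dimethyl-2-(4-methylpent-3-en-1-yl)cyclohex-1-en-1-olate | COc1ccc(OCOC)c(C[C@@]2(C)[C@@H](C)CCC(O[Li])=C2CCC=C(C)C)c1OCOC | intermediate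
22 | (2S,3S,4S)-3-{[3-methoxy-2,6-bis(methoxymethoxy)phenyl]methyl}-3,4-dimethyl-2-(4-methylpent-3-en-1-yl)cyclohexan-1-one | COc1ccc(OCOC)c(C[C@@]2(C)[C@@H](C)CCC(=O)[C@H]2CCC=C(C)C)c1OCOC | intermediate
23 | (1S,2S,4aR,8aS)-1-{[3-methoxy-2,6-bis(methoxymethoxy)phenyl]methyl}-1,2,5,5-tetramethyloctahydronaphthalen-4a(2H)-ol | COc1ccc(OCOC)c(C[C@@]2(C)[C@@H](C)CC[C@@]3(O)[C@H]2CCCC3(C)C)c1OCOC | intermediate
24 | 2-{[(1S,2S,4aR,8aS)-4a-hydroxy-1,2,5,5-tetramethyldecahydronaphthalen-1-yl]methyl}-4-methoxybenzene-1,3-diol | COc1ccc(O)c(C[C@@]2(C)[C@@H](C)CC[C@@]3(O)[C@H]2CCCC3(C)C)c1O | intermediate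
25 | 2-hydroxy-3-{[(1S,2S,4aR,8aS)-4a-hydroxy-1,2,5,5-tetramethyldecahydronaphthalen-1-yl]methyl}-5-methoxycyclohexa-2,5-diene-1,4-dione | COC1=CC(=O)C(O)=C(C[C@@]2(C)[C@@H](C)CC[C@@]3(O)[C@H]2CCCC3(C)C)C1=O | target

**Step count and risks**

Total step count: 11. Longest linear sequence: 10 steps (steps 1–6 and 8–11).

Step 8 (key step). What may go wrong: proton transfer from C6 of 13 to the hindered tertiary carbanion 18 (enolization instead of carbonyl addition), or competing migration of the methylene carbon C6. Fallback, setting out from 13 and coming back at 23: the parent carbenoid is used and ring A is closed by two-electron chemistry. Dibromomethyllithium 16, generated from 14 with lithium 2,2,6,6-tetramethylpiperidide in the presence of 13 at −78 °C, adds to give the dibromomethyl carbinol F1. Two equivalents of n-BuLi then bring about the same ring enlargement to the lithium enolate F2, which is allylated with allyl bromide and equilibrated at C10 (NaOMe, MeOH) to the equatorial 2-allyl ketone F3. Prenylmagnesium chloride adds through its substituted terminus, from the equatorial side of C5, to give the dienol F4. Ring-closing metathesis (second-generation Grubbs catalyst) gives the octalinol F5, and hydrogenation (H2, Pd/C) gives 23.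

Step 9. What may go wrong: reduction of the C4 radical to the alkane before it reaches the hindered carbonyl, or β-scission of the C5 alkoxy radical back to open-chain material. Fallback, setting out from 22 and coming back at 23: mCPBA gives the epoxide F6. Cp2TiCl (trivalent titanium, from Cp2TiCl2 and Zn) opens it to the same C4 tertiary radical, now with a titanium alkoxide on C3, and the alkoxy radical formed on addition to C5 is captured at once by a second titanium centre, giving the diol F7. The secondary C3 hydroxyl is then removed by Barton–McCombie deoxygenation through the xanthate F8 (NaH, CS2, MeI; then Bu3SnH, AIBN), giving 23.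

Step 4. What may go wrong: slow capture of the zinc enolate by the di-ortho-substituted aldehyde 6, so that the enolate equilibrates or condenses with 7 and regiocontrol is lost. Fallback, setting out from 7 and coming back at 9: the conjugate addition is run with Me3SiOTf as trap to give the silyl enol ether F9, which is isolated and joined to 6 in a Mukaiyama aldol addition (BF3·OEt2, CH2Cl2, −78 °C) to give 9.

**Further compounds**

F1 | step 8 | (2S,3S)-1-(dibromomethyl)-2-(ArCH2)-2,3-dimethylcyclopentan-1-ol, both C1 epimers | COc1ccc(OCOC)c(C[C@@]2(C)[C@@H](C)CCC2(O)C(Br)Br)c1OCOC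
F2 | step 8 | lithium (3S,4S)-3-(ArCH2)-3,4-dimethylcyclohex-1-en-1-olate | COc1ccc(OCOC)c(C[C@@]2(C)[C@@H](C)CCC(O[Li])=C2)c1OCOC
F3 | step 8 | (2S,3S,4S)-3-(ArCH2)-3,4-dimethyl-2-(prop-2-en-1-yl)cyclohexan-1-one | COc1ccc(OCOC)c(C[C@@]2(C)[C@@H](C)CCC(=O)[C@H]2CC=C)c1OCOC
F4 | step 8 | (1R,2S,3S,4S)-3-(ArCH2)-3,4-dimethyl-1-(2-methylbut-3-en-2-yl)-2-(prop-2-en-1-yl)cyclohexan-1-ol | COc1ccc(OCOC)c(C[C@@]2(C)[C@@H](C)CC[C@](O)(C(C)(C)C=C)[C@H]2CC=C)c1OCOC
F5 | step 8 | analogue of 23 with a C2=C3 double bond in ring A (octalinol) | COc1ccc(OCOC)c(C[C@@]2(C)[C@@H](C)CC[C@@]3(O)[C@H]2CC=CC3(C)C)c1OCOC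
F6 | step 9 | (2S,3S,4S)-3-(ArCH2)-2-[2-(3,3-dimethyloxiran-2-yl)ethyl]-3,4-dimethylcyclohexan-1-one, both epoxide epimers | COc1ccc(OCOC)c(C[C@@]2(C)[C@@H](C)CCC(=O)[C@H]2CCC3OC3(C)C)c1OCOC
F7 | step 9 | (1S,2S,4aR,8aS)-1-(ArCH2)-1,2,5,5-tetramethyloctahydronaphthalene-4a,6(2H)-diol, both C6 epimers | COc1ccc(OCOC)c(C[C@@]2(C)[C@@H](C)CC[C@@]3(O)[C@H]2CCC(O)C3(C)C)c1OCOC
F8 | step 9 | S-methyl xanthate of the secondary hydroxyl of F7 | COc1ccc(OCOC)c(C[C@@]2(C)[C@@H](C)CC[C@@]3(O)[C@H]2CCC(OC(=S)SC)C3(C)C)c1OCOC
F9 | step 4 | (S)-trimethyl[(3-methylcyclopent-1-en-1-yl)oxy]silane | C[Si](C)(C)OC1=C[C@@H](C)CC1
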